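## Structural features

The target is a depsidone. Rings A and B are benzene rings joined twice: by a diaryl ether oxygen and by an ester whose carbonyl carbon sits on ring A and whose oxygen sits on ring B, which closes a seven-membered dioxepinone. Ring A is pentasubstituted and carries in sequence the lactone carbonyl, a methyl group, one C–H, a phenol, a formyl group hydrogen-bonded to that phenol, and the ether oxygen. Ring B is hexasubstituted: lactone oxygen, methyl, the carbon bearing the pyranone carbonyl, the pyran oxygen, a free phenol and the ether oxygen follow one another, so four contiguous oxygens each end in a different role. A 2,2-dimethylpyran-4-one is fused to ring B through the pyran oxygen and the adjacent ring carbon (a 2,2-dimethylchroman-4-one unit). There is no stereocentre, so no stereochemical relationship has to be set. The fragile elements are the aryl ester (base, nucleophiles), the aldehyde, the air-sensitive catechol intermediates, and hydroxy diaryl ethers that can undergo Smiles rearrangement under base. The real difficulty is regiochemical: saturating ring B with six different substituents and joining the rings with ester and ether in the right orientation. The key step uses the oxygen–carbon pair of ring B that holds the pyranone: the phenol oxygen of a salicylaldehyde becomes O1 and its formyl carbon becomes C4 of the chromanone, while the alkene supplies C2 with both methyl groups and C3.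

## Logic of the disconnections

21 to 20. The two O–CH3 bonds (ring A phenol, ring B C8 phenol) are the last to be cleaved. Both phenols stay masked until the lactone exists, because a free C8 hydroxyl would be a second oxygen ortho to the ether and could lactonise instead of the C6 oxygen. Nothing is simplified structurally; the demand is that one reagent removes a chelated methyl ether and a hindered, non-chelated one without opening the lactone.

20 to 18 (through 19). The ester C(=O)–O(ring B) bond is cut. It is the most labile skeletal bond and is therefore formed last; cutting it opens the seven-membered ring to a diaryl ether. The demand is that the acid is released and cyclised without base, since base could move the aryl group between the two ring B oxygens. For that reason 18 carries an acid-labile ester.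

18 to 12 and 17. The ether O–C(ring A) bond is cut. This is the convergent cut that divides the molecule into two arenes; the ring A carbon lies between a formyl and an ester group and is an electrophile. The demand is that the C7 oxygen of 12, not the C6 oxygen, is arylated, which rests on the higher acidity of the hydroxyl para to the ketone and on monoanion conditions.

12 to 10 to 9 to 8. The C6–O bond is traced back to a C6–CHO bond, the C7 methyl ether is restored, and the C6–CHO bond is cut. The formyl group serves twice: it marks its neighbouring methoxy group for chelation-controlled cleavage, which tells O7 from O8 without a separate protecting-group scheme, and it then becomes the C6 hydroxyl. Ring B returns to one C–H and two like ethers. The demands are formylation at a flanked position of a ketone-bearing ring, mono-demethylation, and an oxidation that leaves the ketone alone.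

8 to 7. The C4 ketone is taken back to the C4 methyl ether that the cycloaddition delivers. The demand is an oxidation selective for that benzylic C–H.

7 to 3 and 4 (through 5 and 6). The C4–C3 and O1–C2 bonds are cut. This removes the whole pyran ring in one operation and leaves a simple salicylaldehyde and a four-carbon alkene of matching polarity. The demands are generation of 6 from a di-ortho-substituted aldehyde, Markovnikov orientation of 4, and suppression of its acid oligomerisation.

3 to 2 to 1. One O–CH3 bond is reinstated and the C–CHO bond is cut. In 1 both free ring positions are equivalent, and in 2 the aldehyde selects which of three ethers is cleaved, namely the oxygen that becomes the pyran oxygen.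

17 to 16 to 14 to 13 (through 15). The C–CO2R bond, the C–CHO bond and the C–Br bond are cut in turn. In 13 the methoxy group directs bromination to its para position, the future carboxyl carbon. Fluorine and methoxy together direct lithiation to the carbon between them, the future formyl carbon. The demand is carbonylation of a hindered bromide without loss of the activated fluoride.

## Other disconnections considered

Alternative 1: The cut removes the lactone oxygen from between the ring A carbonyl and ring B, so the depsidone core A2 contracts to xanthone A1. In the forward step CF3CO3H adds to the ketone of A1 and the ring B carbon migrates to oxygen (Baeyer–Villiger ring expansion) to give A2.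
- In favour: A1 is a robust tricycle that a ring A salicylic acid and a ring B phenol could give by acylation and cyclodehydration. The ring A aldehyde is held as an acetoxymethyl group and cannot undergo Dakin cleavage.
- Against: the xanthone carbonyl is a doubly vinylogous ester flanked by two peri methyl groups and should be a poor acceptor for a peracid. A peracid strong enough may attack the electron-rich ring B instead. The orientation depends on the ring B carbon migrating in preference to the ring A carbon.
- Against: after the key step ring B still lacks the pyranone. Acylation at its last C–H, selective unmasking of one of two methyl ethers, ring closure and oxidation of the acetoxymethyl group would all follow on a sensitive lactone.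
- Comparison: the chosen plan completes ring B, pyranone included, at 8 before any fragile bond exists. Its key step is an ionic cycloaddition with close precedent, whereas this one is an oxygen insertion of uncertain rate. Step economy is about level or somewhat worse.
- Where it is better: the question of which catechol oxygen becomes ether and which ester (step 11) does not arise.

Alternative 2: The cut opens ring B between the carbon that will carry the lactone oxygen and the methyl-bearing carbon, taking hydroquinone diaryl ether A4 back to cyclobutenone A3. In the forward step, heating A3 opens the four-membered ring to a dienylketene, which closes by 6π electrocyclisation and tautomerises to A4.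
- In favour: all four ring B oxygens arrive differentiated, and only one free hydroxyl is ortho to the ether, so lactonisation is unambiguous. The hindered diaryl ether comes from addition–elimination of a ring A phenoxide on a squarate ester.
- Against: the propenyl nucleophile must pick the right carbonyl of an unsymmetrical cyclobutenedione in the presence of the ring A ester. A4 is an air-sensitive hydroquinone. The ring A phenol partner needs its own multistep synthesis.
- Against: the pyranone must still be fused onto the remaining C–H and the para hydroxyl under strong acid.
- Comparison: ring B is built from a four-membered ring where the chosen plan starts from an arene with three oxygens in place, so step economy is worse.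
- Where it is equal or better: the thermal pericyclic cascade is the equal of the chosen key step in reliability. It is better in oxygen differentiation, needing no formylation–Dakin pair and no selective demethylation.

Alternative 3: The cut replaces the ester oxygen–ring B bond by a C–H bond, taking depsidone catechol A6 back to diaryl ether acid A5. In the forward step, anodic oxidation turns the catechol of A5 into an ortho-quinone; the ring A carboxylate adds in a 1,4 sense at the free carbon next to the ether-bearing carbon, and enolisation gives A6.
- In favour: no oxygen has to be installed beforehand, which would save the formylation, demethylation and Dakin steps. No stoichiometric oxidant is used, the tether allows only one site, and the acyloxy group should make A6 harder to oxidise than A5.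
- Against: A5 requires arylation of a terminal hydroxyl of a 1,2,3-trioxygenated toluene, whose central hydroxyl is the more acidic. The ortho-quinone can add water or dimerise before a seven-membered ring closes.
- Against: the pyranone must again be added last, under strong acid, to a lactone bearing a free catechol.
- Comparison: the mechanism is less secure than the chosen cycloaddition and SNAr pair, and the hardest ring is postponed to the end.
- Where it is better: step economy, on paper.

Key step: step 3

Assumption: compound 7 is formed as a racemate; its single stereocentre is removed in step 4 and the target is achiral, so no stereocontrol is needed anywhere.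

## Route

Step 1
Reactants: 1 3,4,5-trimethoxytoluene
Product: 2 2,3,4-trimethoxy-6-methylbenzaldehyde
Conditions: POCl3, DMF, 0 → 80 °C; then H2O
Reagents that add atoms: N,N-dimethylformamide, CN(C)C=O (formyl carbon); water, O (formyl oxygen)
Why: Vilsmeier–Haack formylation of an arene activated by three methoxy groups; the two free positions are equivalent by symmetry, so only one aldehyde can form.

Step 2
Reactants: 2 2,3,4-trimethoxy-6-methylbenzaldehyde
Product: 3 2-hydroxy-3,4-dimethoxy-6-methylbenzaldehyde
Conditions: BCl3 (1.1 equiv), CH2Cl2, −78 → 0 °C; then H2O
Reagents that add atoms: none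
Why: Chelation-controlled ether cleavage: BCl3 bridges the aldehyde oxygen and the ortho methoxy oxygen in a six-membered chelate and chloride removes that methyl group; with about one equivalent at low temperature the other two ethers should remain, and the freed phenol is the future pyran oxygen.

Step 3
Reactants: 3 2-hydroxy-3,4-dimethoxy-6-methylbenzaldehyde; 4 isobutene (excess, condensed)
Product: 7 4,7,8-trimethoxy-2,2,5-trimethylchroman (racemic), via dimethyl acetal 5 (not isolated), via methoxy ortho-quinone methide 6 (not isolated)
Conditions: HC(OMe)3 (1.5 equiv), TfOH (5 mol %), CH2Cl2, −40 → 0 °C, sealed vessel; then Et3N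
Reagents that add atoms: trimethyl orthoformate, COC(OC)OC
Why: Transacetalisation with the orthoformate gives 5, and acid-promoted loss of methanol gives 6 in its O-protonated form, a 2-hydroxybenzyl oxocarbenium ion. The CH2 terminus of 4 attacks the exocyclic carbon (C4–C3 bond) and the phenolic oxygen captures the developing tertiary cation (O1–C2 bond), an asynchronous inverse-electron-demand oxa-[4+2] cycloaddition. The closest known reaction type is the acid-catalysed three-component coupling of salicylaldehydes, orthoformates and alkenes to 4-alkoxychromans through ortho-quinone methides. The one ring closed is the six-membered pyran ring, formed in a [4+2] sense; if the process is stepwise, the phenol oxygen closes a six-membered ring onto the tertiary cation. The new C4 stereocentre is formed without control, as a racemate, and is erased in step 4. The selectivity needed is regiochemical: the gem-dimethyl carbon must end on oxygen, which the Markovnikov polarity of 4 secures because only its disubstituted carbon can carry cationic character. Oligomerisation of 4 and re-ionisation of the benzylic ether of 7 (elimination to a chromene) are held back by catalytic acid, low temperature and the amine quench.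

Step 4
Reactants: 7 4,7,8-trimethoxy-2,2,5-trimethylchroman
Product: 8 7,8-dimethoxy-2,2,5-trimethylchroman-4-one
Conditions: DDQ (1.5 equiv), CH2Cl2/H2O, 0 °C → rt
Reagents that add atoms: water, O
Why: DDQ oxidation of an electron-rich benzylic ether: hydride abstraction at C4 gives a cation stabilised by the ortho ring oxygen and the para methoxy group, water adds and methanol is lost to leave the aryl ketone; the quaternary C2 excludes dehydrogenation to a chromone.

Step 5
Reactants: 8 7,8-dimethoxy-2,2,5-trimethylchroman-4-one
Product: 9 7,8-dimethoxy-2,2,5-trimethyl-4-oxochroman-6-carbaldehyde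
Conditions: Cl2CHOMe, TiCl4, CH2Cl2, −20 → 0 °C; then H2O
Reagents that add atoms: dichloromethyl methyl ether, COC(Cl)Cl (formyl carbon); water, O (formyl oxygen)
Why: Rieche formylation; C6 is the only free ring position and is para to the pyran oxygen, ortho to the C7 methoxy group and meta to the ketone-bearing carbon, so it should stay nucleophilic enough despite the ketone.

Step 6
Reactants: 9 7,8-dimethoxy-2,2,5-trimethyl-4-oxochroman-6-carbaldehyde
Product: 10 7-hydroxy-8-methoxy-2,2,5-trimethyl-4-oxochroman-6-carbaldehyde
Conditions: BCl3 (1.2 equiv), CH2Cl2, −78 → −10 °C; then H2O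
Reagents that add atoms: none
Why: Chelation-controlled demethylation as in step 2: only the C7 methoxy group is ortho to the aldehyde and can enter the six-membered boron chelate, whereas the C8 methoxy group has no carbonyl partner (the ring ketone oxygen points away from O1), so with limited reagent at low temperature it should remain.

Step 7
Reactants: 10 7-hydroxy-8-methoxy-2,2,5-trimethyl-4-oxochroman-6-carbaldehyde
Product: 12 6,7-dihydroxy-8-methoxy-2,2,5-trimethylchroman-4-one, via aryl formate 11 (not isolated)
Conditions: 30% aq H2O2, NaOH, THF/H2O, 0 °C, Ar; then aq HCl
Reagents that add atoms: hydrogen peroxide, OO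
Why: Dakin oxidation of an ortho-hydroxybenzaldehyde: hydroperoxide adds to the aldehyde, the electron-rich aryl group migrates to oxygen to give 11, and hydroxide cleaves the formate; the ketone is inert to basic H2O2, and exclusion of air with prompt acidification should protect the catechol.

Step 8
Reactants: 13 3-fluoro-5-methylanisole
Product: 14 4-bromo-3-fluoro-5-methylanisole
Conditions: NBS, MeCN, 0 °C → rt
Reagents that add atoms: N-bromosuccinimide, O=C1CCC(=O)N1Br
Why: Electrophilic aromatic bromination with NBS in a polar solvent goes para to the methoxy group; that position, between F and CH3, is the carbon that will carry the carboxyl group.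

Step 9
Reactants: 14 4-bromo-3-fluoro-5-methylanisole
Product: 16 3-bromo-2-fluoro-6-methoxy-4-methylbenzaldehyde, via aryllithium 15 (not isolated)
Conditions: LiN(i-Pr)2, THF, −78 °C; DMF, −78 °C; then aq HCl
Reagents that add atoms: N,N-dimethylformamide, CN(C)C=O
Why: Directed ortho-metalation followed by formylation: the proton flanked by F and OCH3 is the most acidic, the amide base does not exchange the bromide, and 15 is kept at −78 °C so that it does not lose LiF to an aryne before DMF traps it.

Step 10
Reactants: 16 3-bromo-2-fluoro-6-methoxy-4-methylbenzaldehyde
Product: 17 4-methoxybenzyl 2-fluoro-3-formyl-4-methoxy-6-methylbenzoate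
Conditions: Pd(OAc)2 (5 mol %), Xantphos (10 mol %), CO (1 atm), 4-methoxybenzyl alcohol, Et3N, toluene, 90 °C
Reagents that add atoms: carbon monoxide, [C-]#[O+]; 4-methoxybenzyl alcohol, COc1ccc(CO)cc1
Why: Palladium-catalysed alkoxycarbonylation of an aryl bromide (oxidative addition to zerovalent palladium, CO insertion, alcoholysis of the acyl complex); the wide-bite-angle ligand suits ortho-substituted bromides at atmospheric CO pressure, Et3N is too weak to form an alkoxide that could displace the fluoride, and the 4-methoxybenzyl ester is chosen so that the acid can later be freed by acid alone.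

Step 11
Reactants: 12 6,7-dihydroxy-8-methoxy-2,2,5-trimethylchroman-4-one; 17 4-methoxybenzyl 2-fluoro-3-formyl-4-methoxy-6-methylbenzoate
Product: 18 4-methoxybenzyl 3-formyl-2-[(6-hydroxy-8-methoxy-2,2,5-trimethyl-4-oxochroman-7-yl)oxy]-4-methoxy-6-methylbenzoate
Conditions: K2CO3 (1.0 equiv), DMF, 50 °C, Ar; then cold aq HCl
Reagents that add atoms: none
Why: Nucleophilic aromatic substitution on a fluoride flanked by an ortho formyl and an ortho ester group; the C7 hydroxyl of 12 is para to the ketone-bearing carbon and the more acidic, so one equivalent of carbonate should give the C7 phenoxide, which arylates in the way 3,4-dihydroxyaryl carbonyl compounds alkylate at the para oxygen, while the remaining hydrogencarbonate is too weak to keep the C6 hydroxyl deprotonated and so should limit Smiles rearrangement.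

Step 12
Reactants: 18 4-methoxybenzyl 3-formyl-2-[(6-hydroxy-8-methoxy-2,2,5-trimethyl-4-oxochroman-7-yl)oxy]-4-methoxy-6-methylbenzoate
Product: 20 O,O'-dimethyl ether of the target depsidone, via hydroxy acid 19 (not isolated)
Conditions: TFA, anisole, CH2Cl2, 0 °C → rt; evaporate; then (CF3CO)2O, toluene, rt
Reagents that add atoms: none
Why: Acidolysis of the 4-methoxybenzyl ester (the benzylic cation is trapped by anisole) frees 19 without base, and activation of the acid by the anhydride lets the C6 hydroxyl close the seven-membered lactone, the usual dehydrative lactonisation of depsidone hydroxy acids; C8 is still methylated, so only one phenol can reach the acyl group.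

Step 13
Reactants: 20 O,O'-dimethyl ether of the target depsidone
Product: 21 target depsidone CNP0271978.0
Conditions: BCl3 (excess), CH2Cl2, −78 °C → rt; then H2O
Reagents that add atoms: none
Why: Boron trichloride ether cleavage: the ring A methoxy group is ortho to the aldehyde and leaves through the chelate, and the C8 methoxy group is flanked by two ether oxygens, twisted out of the ring plane and thus a hindered, Lewis-basic ether of the kind BCl3 cleaves; the lactone, the diaryl ether and the non-chelated pyran ether should persist.

## Compound list

1 | 3,4,5-trimethoxytoluene | COc1cc(C)cc(OC)c1OC | starting material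
2 | 2,3,4-trimethoxy-6-methylbenzaldehyde | COc1cc(C)c(C=O)c(OC)c1OC | intermediate
3 | 2-hydroxy-3,4-dimethoxy-6-methylbenzaldehyde | COc1cc(C)c(C=O)c(O)c1OC | intermediate
4 | isobutene (2-methylpropene) | CC(C)=C | starting material
5 | 2-(dimethoxymethyl)-5,6-dimethoxy-3-methylphenol | COC(OC)c1c(C)cc(OC)c(OC)c1O | intermediate (not isolated)
6 | 6-(methoxymethylidene)-2,3-dimethoxy-5-methylcyclohexa-2,4-dien-1-one (exocyclic alkene geometry not defined; reacts as its O-protonated form) | COC=C1C(C)=CC(OC)=C(OC)C1=O | intermediate (not isolated)
7 | 4,7,8-trimethoxy-2,2,5-trimethylchroman (racemic at C4) | COC1CC(C)(C)Oc2c(OC)c(OC)cc(C)c21 | intermediate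
8 | 7,8-dimethoxy-2,2,5-trimethylchroman-4-one | COc1cc(C)c2c(c1OC)OC(C)(C)CC2=O | intermediate
9 | 7,8-dimethoxy-2,2,5-trimethyl-4-oxochroman-6-carbaldehyde | COc1c(C=O)c(C)c2c(c1OC)OC(C)(C)CC2=O | intermediate
10 | 7-hydroxy-8-methoxy-2,2,5-trimethyl-4-oxochroman-6-carbaldehyde | COc1c(O)c(C=O)c(C)c2c1OC(C)(C)CC2=O | intermediate
11 | 7-hydroxy-8-methoxy-2,2,5-trimethyl-4-oxochroman-6-yl formate | COc1c(O)c(OC=O)c(C)c2c1OC(C)(C)CC2=O | intermediate (not isolated)
12 | 6,7-dihydroxy-8-methoxy-2,2,5-trimethylchroman-4-one | COc1c(O)c(O)c(C)c2c1OC(C)(C)CC2=O | intermediate
13 | 3-fluoro-5-methylanisole | COc1cc(C)cc(F)c1 | starting material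
14 | 4-bromo-3-fluoro-5-methylanisole (2-bromo-1-fluoro-5-methoxy-3-methylbenzene) | COc1cc(C)c(Br)c(F)c1 | intermediate
15 | (3-bromo-2-fluoro-6-methoxy-4-methylphenyl)lithium | COc1cc(C)c(Br)c(F)c1[Li] | intermediate (not isolated)
16 | 3-bromo-2-fluoro-6-methoxy-4-methylbenzaldehyde | COc1cc(C)c(Br)c(F)c1C=O | intermediate
17 | 4-methoxybenzyl 2-fluoro-3-formyl-4-methoxy-6-methylbenzoate | COc1ccc(COC(=O)c2c(C)cc(OC)c(C=O)c2F)cc1 | intermediate
18 | 4-methoxybenzyl 3-formyl-2-[(6-hydroxy-8-methoxy-2,2,5-trimethyl-4-oxochroman-7-yl)oxy]-4-methoxy-6-methylbenzoate | COc1ccc(COC(=O)c2c(C)cc(OC)c(C=O)c2Oc2c(O)c(C)c3c(c2OC)OC(C)(C)CC3=O)cc1 | intermediate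
19 | 3-formyl-2-[(6-hydroxy-8-methoxy-2,2,5-trimethyl-4-oxochroman-7-yl)oxy]-4-methoxy-6-methylbenzoic acid | OC(=O)c1c(C)cc(OC)c(C=O)c1Oc1c(O)c(C)c2c(c1OC)OC(C)(C)CC2=O | intermediate (not isolated)
20 | O,O'-dimethyl ether of the target depsidone (OCH3 on the ring A phenol and on the ring B phenol) | Cc1cc(OC)c(C=O)c2c1C(=O)Oc1c(C)c3c(c(OC)c1O2)OC(C)(C)CC3=O | intermediate
21 | target depsidone CNP0271978.0 (ring A: CH3, OH, CHO; ring B: CH3, OH, fused 2,2-dimethylpyran-4-one) | Cc1cc(O)c(C=O)c2c1C(=O)Oc1c(C)c3c(c(O)c1O2)OC(C)(C)CC3=O | target

## Step count and least certain steps

Total: 13 steps. Longest linear sequence: 10 steps (steps 1 to 7, then 11 to 13); the ring A branch (steps 8 to 10) joins at step 11.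

Step 3 (key step). The process most likely to fail is cationic oligomerisation of 4, which consumes the alkene and buries the catalyst. A second failure mode is re-ionisation of the benzylic ether of the product, leading to elimination or a second alkene addition. The hydrogen-bonded, di-ortho-substituted aldehyde may also be slow to form 6. Fallback, setting out from 1 and returning at 8: Friedel–Crafts acetylation with AcCl and AlCl3 in CH2Cl2, in which the aluminium chelate also removes the methyl group ortho to the new ketone, should give 1-(2-hydroxy-3,4-dimethoxy-6-methylphenyl)ethanone F1. Kabbe condensation of F1 with acetone and pyrrolidine (enamine aldol, dehydration, oxa-Michael closure) would then give the chromanone 8 directly, replacing steps 1 to 4.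

Step 11. The likely failure is loss of regiocontrol. Arylation could occur at the C6 oxygen through the minor, more nucleophilic phenoxide or through a dianion. Alternatively, base-induced migration of the aryl group from O7 to O6 through a spiro Meisenheimer intermediate (Smiles rearrangement) could occur after the coupling. Either would lead to the isomeric depsidone. Fallback, setting out from 10 and returning at 19:
- Benzylation (BnBr, K2CO3, DMF) would give 7-benzyloxy-8-methoxy-2,2,5-trimethyl-4-oxochroman-6-carbaldehyde F2.
- Baeyer–Villiger oxidation with mCPBA and methanolysis of the formate (K2CO3, MeOH) would give 7-benzyloxy-6-hydroxy-8-methoxy-2,2,5-trimethylchroman-4-one F3.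
- MOMCl and i-Pr2NEt would give 7-benzyloxy-8-methoxy-6-(methoxymethoxy)-2,2,5-trimethylchroman-4-one F4.
- Hydrogenolysis (H2, Pd/C, EtOAc) would give 7-hydroxy-8-methoxy-6-(methoxymethoxy)-2,2,5-trimethylchroman-4-one F5, in which only the C7 oxygen is free.
- SNAr with 17 (K2CO3, DMF) would give 4-methoxybenzyl 3-formyl-4-methoxy-2-{[8-methoxy-6-(methoxymethoxy)-2,2,5-trimethyl-4-oxochroman-7-yl]oxy}-6-methylbenzoate F6.
- TFA would remove the acetal and the ester together to give 19, which is lactonised as in step 12.

Step 13. The likely failure is incomplete cleavage of the hindered but non-chelated C8 methyl ether. Forcing the reaction would risk opening the lactone or the pyranone. Fallback, setting out from 9 and returning at 21, with the C8 oxygen carried as a benzyl ether: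
- Excess BCl3 (CH2Cl2, rt) should remove both methyl groups of 9, the second assisted by the neighbouring aryloxyboron group, giving 7,8-dihydroxy-2,2,5-trimethyl-4-oxochroman-6-carbaldehyde F10.
- Alkylation of the dianion (NaH, 2.2 equiv; BnBr, 1 equiv; DMF) at the less acidic, more nucleophilic oxygen would give 8-benzyloxy-7-hydroxy-2,2,5-trimethyl-4-oxochroman-6-carbaldehyde F11.
- Dakin oxidation as in step 7 would give 8-benzyloxy-6,7-dihydroxy-2,2,5-trimethylchroman-4-one F12.
- SNAr with 17 as in step 11 would give 4-methoxybenzyl 2-[(8-benzyloxy-6-hydroxy-2,2,5-trimethyl-4-oxochroman-7-yl)oxy]-3-formyl-4-methoxy-6-methylbenzoate F13.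
- TFA would give 2-[(8-benzyloxy-6-hydroxy-2,2,5-trimethyl-4-oxochroman-7-yl)oxy]-3-formyl-4-methoxy-6-methylbenzoic acid F14.
- (CF3CO)2O would give the 8-O-benzyl ring A O-methyl depsidone F15.
- BCl3 with pentamethylbenzene at −78 °C, which cleaves benzyl ethers and chelated methyl ethers readily, would then give 21.

Step 10. The likely failures are slow oxidative addition or CO insertion at the bromide flanked by F and CH3, and displacement of the activated fluoride by the alcohol at the temperature needed. Fallback, setting out from 16 and returning at 17:
- Acetalisation (ethylene glycol, TsOH, toluene, reflux) would give 2-(3-bromo-2-fluoro-6-methoxy-4-methylphenyl)-1,3-dioxolane F7.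
- Bromine–lithium exchange (n-BuLi, THF, −78 °C) and carboxylation with CO2 would give 3-(1,3-dioxolan-2-yl)-2-fluoro-4-methoxy-6-methylbenzoic acid F8.
- Alkylation of the carboxylate (4-methoxybenzyl chloride, K2CO3, DMF) would give 4-methoxybenzyl 3-(1,3-dioxolan-2-yl)-2-fluoro-4-methoxy-6-methylbenzoate F9.
- Mild hydrolysis of the acetal (dilute aq HCl, THF, rt) would give 17.

## Further compounds

F1 | step 3 | 1-(2-hydroxy-3,4-dimethoxy-6-methylphenyl)ethanone | CC(=O)c1c(C)cc(OC)c(OC)c1O
F2 | step 11 | 7-benzyloxy-8-methoxy-2,2,5-trimethyl-4-oxochroman-6-carbaldehyde | COc1c(OCc2ccccc2)c(C=O)c(C)c2c1OC(C)(C)CC2=O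
F3 | step 11 | 7-benzyloxy-6-hydroxy-8-methoxy-2,2,5-trimethylchroman-4-one | COc1c(OCc2ccccc2)c(O)c(C)c2c1OC(C)(C)CC2=O
F4 | step 11 | 7-benzyloxy-8-methoxy-6-(methoxymethoxy)-2,2,5-trimethylchroman-4-one | COc1c(OCc2ccccc2)c(OCOC)c(C)c2c1OC(C)(C)CC2=O
F5 | step 11 | 7-hydroxy-8-methoxy-6-(methoxymethoxy)-2,2,5-trimethylchroman-4-one | COc1c(O)c(OCOC)c(C)c2c1OC(C)(C)CC2=O
F6 | step 11 | 4-methoxybenzyl 3-formyl-4-methoxy-2-{[8-methoxy-6-(methoxymethoxy)-2,2,5-trimethyl-4-oxochroman-7-yl]oxy}-6-methylbenzoate | COc1ccc(COC(=O)c2c(C)cc(OC)c(C=O)c2Oc2c(OCOC)c(C)c3c(c2OC)OC(C)(C)CC3=O)cc1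
F7 | step 10 | 2-(3-bromo-2-fluoro-6-methoxy-4-methylphenyl)-1,3-dioxolane | COc1cc(C)c(Br)c(F)c1C1OCCO1
F8 | step 10 | 3-(1,3-dioxolan-2-yl)-2-fluoro-4-methoxy-6-methylbenzoic acid | COc1cc(C)c(C(=O)O)c(F)c1C1OCCO1
F9 | step 10 | 4-methoxybenzyl 3-(1,3-dioxolan-2-yl)-2-fluoro-4-methoxy-6-methylbenzoate | COc1ccc(COC(=O)c2c(C)cc(OC)c(C3OCCO3)c2F)cc1
F10 | step 13 | 7,8-dihydroxy-2,2,5-trimethyl-4-oxochroman-6-carbaldehyde | O=Cc1c(C)c2c(c(O)c1O)OC(C)(C)CC2=O
F11 | step 13 | 8-benzyloxy-7-hydroxy-2,2,5-trimethyl-4-oxochroman-6-carbaldehyde | O=Cc1c(C)c2c(c(OCc3ccccc3)c1O)OC(C)(C)CC2=O
F12 | step 13 | 8-benzyloxy-6,7-dihydroxy-2,2,5-trimethylchroman-4-one | Cc1c(O)c(O)c(OCc2ccccc2)c2c1C(=O)CC(C)(C)O2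
F13 | step 13 | 4-methoxybenzyl 2-[(8-benzyloxy-6-hydroxy-2,2,5-trimethyl-4-oxochroman-7-yl)oxy]-3-formyl-4-methoxy-6-methylbenzoate | COc1ccc(COC(=O)c2c(C)cc(OC)c(C=O)c2Oc2c(O)c(C)c3c(c2OCc4ccccc4)OC(C)(C)CC3=O)cc1
F14 | step 13 | 2-[(8-benzyloxy-6-hydroxy-2,2,5-trimethyl-4-oxochroman-7-yl)oxy]-3-formyl-4-methoxy-6-methylbenzoic acid | OC(=O)c1c(C)cc(OC)c(C=O)c1Oc1c(O)c(C)c2c(c1OCc3ccccc3)OC(C)(C)CC2=O
F15 | step 13 | 8-O-benzyl ring A O-methyl ether of the target depsidone | Cc1cc(OC)c(C=O)c2c1C(=O)Oc1c(C)c3c(c(OCc4ccccc4)c1O2)OC(C)(C)CC3=O
A1 | alternative 1 | 3-acetoxy-4-(acetoxymethyl)-5,6-dimethoxy-1,8-dimethyl-9H-xanthen-9-one | Cc1cc(OC(C)=O)c(COC(C)=O)c2Oc3c(OC)c(OC)cc(C)c3C(=O)c12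
A2 | alternative 1 | depsidone core with acetate and acetoxymethyl on ring A and two methyl ethers on ring B | Cc1cc(OC(C)=O)c(COC(C)=O)c2c1C(=O)Oc1c(C)cc(OC)c(OC)c1O2
A3 | alternative 2 | methyl 3-(1,3-dioxolan-2-yl)-2-{[4-hydroxy-3-methoxy-2-oxo-4-((E)-prop-1-enyl)cyclobut-3... written as 2-aryloxy-4-hydroxy-3-methoxy-4-((E)-prop-1-enyl)cyclobut-2-en-1-one, aryl = 2-(methoxycarbonyl)-6-(1,3-dioxolan-2-yl)-5-methoxy-3-methylphenyl (racemic) | COC(=O)c1c(C)cc(OC)c(C2OCCO2)c1OC1=C(OC)C(O)(/C=C/C)C1=O
A4 | alternative 2 | methyl 2-(2,5-dihydroxy-6-methoxy-3-methylphenoxy)-3-(1,3-dioxolan-2-yl)-4-methoxy-6-methylbenzoate | COC(=O)c1c(C)cc(OC)c(C2OCCO2)c1Oc1c(O)c(C)cc(O)c1OC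
A5 | alternative 3 | 2-(2,3-dihydroxy-5-methylphenoxy)-3-formyl-4-methoxy-6-methylbenzoic acid | Cc1cc(OC)c(C=O)c(Oc2cc(C)cc(O)c2O)c1C(=O)O
A6 | alternative 3 | depsidone catechol lacking the pyranone (ring A O-methyl ether) | Cc1cc(OC)c(C=O)c2c1C(=O)Oc1c(C)cc(O)c(O)c1O2
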